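Numbering follows the target SMILES: C1 (CH–CO2Me), C2, C3 (quaternary), C4 (NCH2), N, C5, C6 (CH–COiPr), C7, C8 (C–CH2OH), C9, C10, C11, C12=C13, C14, C15, C16. Ring A = N-C4-C3-C8-C9-C5, B = C5-C6-C7-C8-C9, C = seven-membered carbocycle, D = C12–C16, E = C1-C2-C3-C13-C14.
Enabling feature: ring-A carbon C3 is quaternary and carries both C4 (bound to N) and the C13=C12 double bond, so N–C4–C3–C13=C12 is the retron of a [2,3]-Stevens shift. Cutting C3–C4 and re-bonding N to C12 enlarges ring A to the seven-membered allylic ammonium ring N-C12-C13=C3-C8-C9-C5 of a 6-azabicyclo[3.2.2]nonene cage.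
Further cuts: N–C12 (allyl-cation capture), N–C5 (reductive amination), C11=C12 (Wittig), C13=C3 (aldol condensation), C1–C2 and C1–C14 (malonate alkylation, Michael addition), C6–C7 and C8–C9 (phosphine [3+2]). The iPr–CO bond comes last, from a C6/C8 lactone used as a temporary ring.
Forward order of rings: B, then E onto D, then C, the lactone bridge, the seven-membered N ring, its contraction to ring A, then decarboxylation and lactone opening.
Stereochemistry: C8/C9 from a chiral phosphine; C14 from a catalytic asymmetric Michael addition; C5 from convex-face hydride delivery; C6 from lactone-driven epimerisation; C12 from the tether (planar cation, convergent), relayed to C3 in the key step; C1 from kinetic protonation.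
Key step: step 17

Remark: 34 is treated as the open hydroxy ketone; reversible closure to the six-membered hemiketal (C8–CH2OH onto the ketone) counts as the same compound.
Remark: in steps 4 and 6 the catalyst antipode is the one that delivers the configuration drawn.

Step 1
Reactants: 1 but-3-en-2-one; 2 formaldehyde
Product: 3 3-(hydroxymethyl)but-3-en-2-one
Conditions: 37% aq. HCHO, DABCO (cat.), THF–H2O, rt
Reagents that add atoms: none
Why: Morita–Baylis–Hillman reaction: the amine adds to the enone and the enolate carbon (future C8) takes up formaldehyde, which becomes the CH2OH carbon; no stereocentre is formed.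

Step 2
Reactants: 3 3-(hydroxymethyl)but-3-en-2-one
Product: 4 3-[(tert-butyldiphenylsilyloxy)methyl]but-3-en-2-one
Conditions: TBDPSCl, imidazole, CH2Cl2, 0 °C to rt
Reagents that add atoms: tert-butyl(chloro)diphenylsilane CC(C)(C)[Si](Cl)(c1ccccc1)c1ccccc1
Why: Standard silylation of a primary alcohol; the bulky, acid-stable group has to survive step 8 and to steer the diastereoselectivity of step 4.

Step 3
Reactants: 5 4-chlorobutanoyl chloride; 6 methyl (triphenylphosphoranylidene)acetate
Product: 8 methyl 6-chlorohexa-2,3-dienoate (racemic), via (2-chloroethyl)ketene 7 (not isolated)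
Conditions: Et3N, CH2Cl2, 0 °C to rt
Reagents that add atoms: none
Why: Dehydrochlorination gives the ketene, whose C=O undergoes Wittig olefination with the stabilised ylide (standard allenoate synthesis); the axial chirality of 8 does not matter because step 4 erases it.

Step 4
Reactants: 4 3-[(tert-butyldiphenylsilyloxy)methyl]but-3-en-2-one; 8 methyl 6-chlorohexa-2,3-dienoate
Product: 9 methyl (3S,4R)-4-acetyl-4-[(tert-butyldiphenylsilyloxy)methyl]-3-(2-chloroethyl)cyclopent-1-ene-1-carboxylate (ring B; acetyl cis to chloroethyl)
Conditions: C2-symmetric binaphthyl phosphepine (10 mol %), toluene, rt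
Reagents that add atoms: none
Why: Lu-type phosphine-catalysed [3+2] annulation of a γ-substituted allenoate with a 1,1-disubstituted acceptor: the phosphine adds to C5 (so racemic 8 converges), C6 attacks C7, and the tertiary enolate C8 closes on C9; the catalyst fixes the absolute sense, and the bulky CH2OTBDPS group should end up trans to the chloroethyl chain, placing the acetyl group cis to it.

Step 5
Reactants: 9 methyl (3S,4R)-4-acetyl-4-[(tert-butyldiphenylsilyloxy)methyl]-3-(2-chloroethyl)cyclopent-1-ene-1-carboxylate
Product: 11 methyl (3S,4R)-4-(bromoacetyl)-4-[(tert-butyldiphenylsilyloxy)methyl]-3-(2-chloroethyl)cyclopent-1-ene-1-carboxylate, via trimethylsilyl enol ether 10 (not isolated)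
Conditions: TMSOTf, Et3N, CH2Cl2, 0 °C; then NBS, THF, −78 to 0 °C
Reagents that add atoms: trimethylsilyl trifluoromethanesulfonate C[Si](C)(C)OS(=O)(=O)C(F)(F)F (silicon only in 10); N-bromosuccinimide O=C1CCC(=O)N1Br
Why: Soft enolisation can only go toward the methyl group because C8 is quaternary, and electrophilic bromination of the silyl enol ether gives the bromomethyl ketone without touching the enoate.

Step 6
Reactants: 12 cyclopent-2-en-1-one; 13 dimethyl malonate
Product: 14 dimethyl 2-[(1R)-3-oxocyclopentyl]propanedioate
Conditions: gallium–sodium bis(binaphthoxide) complex (10 mol %), NaOt-Bu (cat.), THF, rt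
Reagents that add atoms: none
Why: Catalytic asymmetric Michael addition of a malonate to a cyclic enone with a heterobimetallic binaphthoxide catalyst, which shields one enone face and sets C14.

Step 7
Reactants: 14 dimethyl 2-[(1R)-3-oxocyclopentyl]propanedioate; 11 methyl (3S,4R)-4-(bromoacetyl)-4-[(tert-butyldiphenylsilyloxy)methyl]-3-(2-chloroethyl)cyclopent-1-ene-1-carboxylate
Product: 15 dimethyl 2-{2-[(1R,2S)-1-[(tert-butyldiphenylsilyloxy)methyl]-2-(2-chloroethyl)-4-(methoxycarbonyl)cyclopent-3-en-1-yl]-2-oxoethyl}-2-[(1R)-3-oxocyclopentyl]propanedioate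
Conditions: NaH, THF–DMF, 0 °C to rt
Reagents that add atoms: none
Why: SN2 alkylation of the malonate anion (the most acidic site) by the α-bromo ketone forms C1–C2 and joins the two enantioenriched halves without touching a stereocentre.

Step 8
Reactants: 15 the 1,6-diketone from step 7
Product: 16 dimethyl (6aR)-3-[ring B substituent as in 15]-4-oxo-4,5,6,6a-tetrahydropentalene-1,1(2H)-dicarboxylate (rings D/E; enone C12(=O)–C13=C3)
Conditions: p-TsOH·H2O (20 mol %), toluene, reflux, Dean–Stark
Reagents that add atoms: none
Why: Acid-catalysed intramolecular aldol condensation of a 1,6-diketone (the 2,7-octanedione to 1-acetyl-2-methylcyclopentene type): only the pairing of the C13 enol with the C3 carbonyl gives a five-membered ring that can dehydrate, the gem-diester helps closure, and acid instead of base avoids retro-Michael loss of the malonate that would erode C14.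

Step 9
Reactants: 16 bicyclic enone chloride
Product: 17 triphenylphosphonium iodide of 16 (C11–PPh3+ I− in place of C11–Cl)
Conditions: NaI, PPh3, MeCN, reflux
Reagents that add atoms: triphenylphosphine c1ccc(cc1)P(c1ccccc1)c1ccccc1; sodium iodide [Na+].[I-]
Why: Finkelstein exchange followed by SN2 quaternisation of the phosphine at primary C11; the β,β-disubstituted enone and the enoate do not retain phosphine.

Step 10
Reactants: 17 phosphonium iodide
Product: 19 tetracyclic diene triester (rings B C D E; C11=C12–C13=C3 diene; C5=C6 enoate; C8 C9 C14 as in 34), via phosphorus ylide 18 (not isolated)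
Conditions: KHMDS (1.05 equiv), THF–toluene, high dilution, −78 °C to 60 °C
Reagents that add atoms: none
Why: Intramolecular Wittig olefination: the phosphonium C–H is the most acidic site, and the non-stabilised ylide attacks the enone carbonyl C12 in 1,2-fashion to close ring C as a cyclohepta-1,3-diene, which is possible because C3 and C10 are cis on ring B.

Step 11
Reactants: 19 tetracyclic diene triester
Product: 21 β-hydroxy ester (C5–OH, C6–CO2Me; C5/C6 epimers), via pinacol boronate 20 (not isolated)
Conditions: B2pin2, CuCl/DPEphos (cat.), NaOt-Bu (cat.), MeOH, THF, rt; then NaBO3·4H2O, THF–H2O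
Reagents that add atoms: bis(pinacolato)diboron CC1(C)OB(OC1(C)C)B1OC(C)(C)C(C)(C)O1 (boron only in 20); sodium perborate [Na+].[O-]OB=O
Why: Copper(I)-catalysed conjugate borylation selects the electron-poor C5=C6 bond over the hindered electron-rich diene and perborate oxidation gives the alcohol; the configuration at C5/C6 is irrelevant because steps 12 and 13 erase it.

Step 12
Reactants: 21 β-hydroxy ester
Product: 22 β-keto ester (C5 ketone; C6 epimerisable)
Conditions: Dess–Martin periodinane, CH2Cl2, rt
Reagents that add atoms: none
Why: Dess–Martin oxidation of the secondary alcohol under neutral conditions gives the β-keto ester, now the only ketone in the molecule.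

Step 13
Reactants: 22 β-keto ester; 23 (aminomethyl)trimethylsilane
Product: 25 β-amino ester (C5–NHCH2SiMe3 cis to C10 as in 34; C6 epimers), via enamino ester 24 (not isolated)
Conditions: AcOH (cat.), 4 Å MS, toluene, 60 °C; then NaBH(OAc)3, AcOH–MeCN, 0 °C
Reagents that add atoms: none
Why: Reductive amination of a β-keto ester through its β-enamino ester: hydride should reach C5 from the convex face of the cis-fused B/C bicycle (the face of H9), which places N on the concave face cis to C10, and the amine brings in N together with C4 and its silyl activating group.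

Step 14
Reactants: 25 β-amino ester
Product: 27 amino lactone (C6–C(=O)–O–CH2–C8 bridge; 3-oxabicyclo[3.2.1]octan-2-one on ring B; C6 as in 34), via hydroxy amino ester 26 (not isolated)
Conditions: TBAF, THF, rt; then DBU (cat.), toluene, 80 °C
Reagents that add atoms: none
Why: Fluoride desilylation, then base equilibration of C6 through the ester enolate; only the epimer with CO2Me cis to C8–CH2OH can lactonise (transesterification), so both C6 epimers funnel into the bridged δ-lactone, which masks alcohol and acyl group and turns C6 into a bridgehead.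

Step 15
Reactants: 27 amino lactone
Product: 29 cage amine (N bonded to C5, C12 and CH2SiMe3; 6-azabicyclo[3.2.2]nonene with C13=C3; N on the face of ring D that bears H14), via allylic chloride hydrochloride 28 (not isolated)
Conditions: HCl (2.2 equiv, Et2O), CH2Cl2, −40 to 0 °C; evaporate; K2CO3, MeCN, rt to 50 °C
Reagents that add atoms: hydrogen chloride Cl (chlorine only in 28)
Why: Markovnikov hydrochlorination of the 1,3-diene (proton to C11) gives the C12–C13–C3 allyl chloride, and after neutralisation the C5 amine alkylates intramolecularly (SN1/SN2′) at C12 to form a six-membered ring rather than at neopentyl C3 (a strained 2-azanorbornane); because the allyl cation is planar, both C12 chlorides converge on the single C12 configuration the tether allows.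

Step 16
Reactants: 29 cage amine
Product: 30 N-methyl-N-(trimethylsilylmethyl)ammonium triflate of the cage (CH2SiMe3 on the side of the C13=C3 bridge)
Conditions: MeOTf, 2,6-di-tert-butyl-4-methylpyridine, CH2Cl2, 0 °C
Reagents that add atoms: methyl trifluoromethanesulfonate COS(=O)(=O)C(F)(F)F
Why: Menshutkin quaternisation: the reagent should approach N from the less hindered side that faces the saturated C10–C11 bridge (next to H5), which pushes the resident CH2SiMe3 group to the side of the C13=C3 bridge, as in quaternisations of tropane-type bridged amines.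

Step 17
Reactants: 30 cage ammonium triflate
Product: 32 lactone diester with the complete ring system (ring A closed; C3 quaternary; C12=C13; N–CH3), via ammonium methylide 31 (not isolated)
Conditions: CsF (dried), DMF, rt
Reagents that add atoms: none
Why: Fluoride removes the silyl group and unmasks the non-stabilised ammonium methylide 31, whose carbanion C4 sits on the alkene side of N; a concerted suprafacial [2,3]-sigmatropic (Stevens/Sommelet-type) shift then forms C4–C3, breaks N–C12 and moves the double bond from C13=C3 to C12=C13. The closest known types are the ring-contracting [2,3]-Stevens rearrangement of cyclic allylic ammonium ylides (tetrahydropyridinium to vinylpyrrolidine) and the fluoride-induced rearrangement of N-methylides made from (trimethylsilylmethyl)ammonium salts. The seven-membered ring N-C12-C13=C3-C8-C9-C5 contracts to ring A (N-C4-C3-C8-C9-C5), which is closed by the C4–C3 bond inside the five-centre envelope transition state of the shift, while the carbocycles stay intact. C3, the only new stereocentre, is controlled by 1,3-chirality transfer from C12 (N leaves and C4 arrives on the same alkene face) and by the cage, which lets C4 reach only that face; the C12 stereocentre is consumed. The step needs [2,3] to win over the [1,2] shift, Hofmann or α′,β-elimination, and E1cB loss of N from C5, and three features secure this: regiospecific ylide generation at the silylated carbon, the syn placement from step 16, and the lactone bridge, which as a bridgehead constraint forbids both a C6 enolate and a C5=C6 bond. In one event the step delivers the second of the vicinal quaternary carbons, the tetrasubstituted alkene in its final position, the piperidine ring and the N-methyl group.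

Step 18
Reactants: 32 lactone diester
Product: 33 lactone monoester (C1–H; CO2Me on the ring-E face of C8 and C15; H1 cis to H14)
Conditions: LiCl, H2O, DMSO, 150 °C
Reagents that add atoms: none
Why: Krapcho demethoxycarbonylation of the gem-diester; the resulting ester enolate should be protonated from the less hindered face of ring E (anti to C8 and C15), which sets C1 kinetically, and no basic step that could equilibrate it precedes the final low-temperature addition.

Step 19
Reactants: 33 lactone monoester
Product: 34 target CNP0152638.1 (1S,3S,5R,6R,8S,9R,14S in the numbering above)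
Conditions: i-PrMgCl, THF, −78 to −40 °C; aq. NH4Cl
Reagents that add atoms: isopropylmagnesium chloride CC(C)[Mg]Cl
Why: Single Grignard addition to a lactone: the exposed bridged δ-lactone is more electrophilic than the hindered secondary methyl ester, the magnesium hemiketal persists until the quench and prevents a second addition, and opening releases C8–CH2OH and the isobutyryl group with C6 unchanged (exo, also the thermodynamic epimer).

Compound list
1 | but-3-en-2-one | CC(=O)C=C | starting material
2 | formaldehyde | C=O | starting material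
3 | 3-(hydroxymethyl)but-3-en-2-one | CC(=O)C(=C)CO | intermediate
4 | 3-[(tert-butyldiphenylsilyloxy)methyl]but-3-en-2-one | CC(=O)C(=C)CO[Si](c1ccccc1)(c1ccccc1)C(C)(C)C | intermediate
5 | 4-chlorobutanoyl chloride | O=C(Cl)CCCCl | starting material
6 | methyl (triphenylphosphoranylidene)acetate | COC(=O)C=P(c1ccccc1)(c1ccccc1)c1ccccc1 | starting material
7 | (2-chloroethyl)ketene | O=C=CCCCl | intermediate
8 | methyl 6-chlorohexa-2,3-dienoate (racemic) | COC(=O)C=C=CCCCl | intermediate
9 | ring B cyclopentene, methyl ketone | COC(=O)C1=C[C@H](CCCl)[C@](CO[Si](c2ccccc2)(c2ccccc2)C(C)(C)C)(C(C)=O)C1 | intermediate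
10 | trimethylsilyl enol ether of 9 | COC(=O)C1=C[C@H](CCCl)[C@](CO[Si](c2ccccc2)(c2ccccc2)C(C)(C)C)(C(=C)O[Si](C)(C)C)C1 | intermediate
11 | ring B bromomethyl ketone | COC(=O)C1=C[C@H](CCCl)[C@](CO[Si](c2ccccc2)(c2ccccc2)C(C)(C)C)(C(=O)CBr)C1 | intermediate
12 | cyclopent-2-en-1-one | O=C1C=CCC1 | starting material
13 | dimethyl malonate | COC(=O)CC(=O)OC | starting material
14 | dimethyl 2-[(1R)-3-oxocyclopentyl]propanedioate | O=C1CC[C@H](C1)C(C(=O)OC)C(=O)OC | intermediate
15 | coupled 1,6-diketone | COC(=O)C(C(=O)OC)(CC(=O)[C@]1(CO[Si](c2ccccc2)(c2ccccc2)C(C)(C)C)CC(C(=O)OC)=C[C@@H]1CCCl)[C@@H]1CCC(=O)C1 | intermediate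
16 | D/E bicyclic enone | COC(=O)C1(C(=O)OC)CC([C@]3(CO[Si](c4ccccc4)(c4ccccc4)C(C)(C)C)CC(C(=O)OC)=C[C@@H]3CCCl)=C2C(=O)CC[C@H]21 | intermediate
17 | phosphonium iodide | COC(=O)C1(C(=O)OC)CC([C@]3(CO[Si](c4ccccc4)(c4ccccc4)C(C)(C)C)CC(C(=O)OC)=C[C@@H]3CC[P+](c4ccccc4)(c4ccccc4)c4ccccc4)=C2C(=O)CC[C@H]21.[I-] | intermediate
18 | phosphorus ylide | COC(=O)C1(C(=O)OC)CC([C@]3(CO[Si](c4ccccc4)(c4ccccc4)C(C)(C)C)CC(C(=O)OC)=C[C@@H]3CC=P(c4ccccc4)(c4ccccc4)c4ccccc4)=C2C(=O)CC[C@H]21 | intermediate
19 | tetracyclic diene triester | COC(=O)C1(C(=O)OC)CC2=C3C(CC[C@H]31)=CC[C@H]4C=C(C(=O)OC)C[C@@]24CO[Si](c5ccccc5)(c5ccccc5)C(C)(C)C | intermediate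
20 | C5 pinacol boronate (C5/C6 epimers) | COC(=O)C1(C(=O)OC)CC2=C3C(CC[C@H]31)=CC[C@H]4C(B5OC(C)(C)C(C)(C)O5)C(C(=O)OC)C[C@@]24CO[Si](c5ccccc5)(c5ccccc5)C(C)(C)C | intermediate
21 | β-hydroxy ester (C5/C6 epimers) | COC(=O)C1(C(=O)OC)CC2=C3C(CC[C@H]31)=CC[C@H]4C(O)C(C(=O)OC)C[C@@]24CO[Si](c5ccccc5)(c5ccccc5)C(C)(C)C | intermediate
22 | β-keto ester (C6 epimerisable) | COC(=O)C1(C(=O)OC)CC2=C3C(CC[C@H]31)=CC[C@H]4C(=O)C(C(=O)OC)C[C@@]24CO[Si](c5ccccc5)(c5ccccc5)C(C)(C)C | intermediate
23 | (aminomethyl)trimethylsilane | C[Si](C)(C)CN | starting material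
24 | β-enamino ester | COC(=O)C1(C(=O)OC)CC2=C3C(CC[C@H]31)=CC[C@H]4C(NC[Si](C)(C)C)=C(C(=O)OC)C[C@@]24CO[Si](c5ccccc5)(c5ccccc5)C(C)(C)C | intermediate
25 | β-amino ester (C6 epimers) | COC(=O)C1(C(=O)OC)CC2=C3C(CC[C@H]31)=CC[C@H]4[C@@H](NC[Si](C)(C)C)C(C(=O)OC)C[C@@]24CO[Si](c5ccccc5)(c5ccccc5)C(C)(C)C | intermediate
26 | hydroxy amino ester (C6 epimers) | COC(=O)C1(C(=O)OC)CC2=C3C(CC[C@H]31)=CC[C@H]4[C@@H](NC[Si](C)(C)C)C(C(=O)OC)C[C@@]24CO | intermediate
27 | amino lactone | COC(=O)C1(C(=O)OC)CC2=C3C(CC[C@H]31)=CC[C@H]4[C@@H](NC[Si](C)(C)C)[C@H]5C[C@@]24COC5=O | intermediate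
28 | allylic chloride hydrochloride (C12 epimers) | COC(=O)C1(C(=O)OC)CC2=C3[C@H]1CCC3(Cl)CC[C@H]4[C@@H](NC[Si](C)(C)C)[C@H]5C[C@@]24COC5=O.Cl | intermediate
29 | cage amine | COC(=O)C1(C(=O)OC)CC2=C3[C@H]1CC[C@]34CC[C@H]5[C@@H](N4C[Si](C)(C)C)[C@H]6C[C@@]25COC6=O | intermediate
30 | cage ammonium triflate | COC(=O)C1(C(=O)OC)CC2=C3[C@H]1CC[C@]34CC[C@H]5[C@@H]([N@+]4(C)C[Si](C)(C)C)[C@H]6C[C@@]25COC6=O.[O-]S(=O)(=O)C(F)(F)F | intermediate
31 | ammonium methylide | COC(=O)C1(C(=O)OC)CC2=C3[C@H]1CC[C@]34CC[C@H]5[C@@H]([N@+]4(C)[CH2-])[C@H]6C[C@@]25COC6=O | intermediate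
32 | ring-contracted lactone diester | COC(=O)C1(C(=O)OC)C[C@@]23CN(C)[C@H]4[C@H]5C[C@]2(COC5=O)[C@H]4CCC2=C3[C@H]1CC2 | intermediate
33 | lactone monoester | COC(=O)[C@H]1C[C@@]23CN(C)[C@H]4[C@H]5C[C@]2(COC5=O)[C@H]4CCC2=C3[C@H]1CC2 | intermediate
34 | CNP0152638.1 | COC(=O)[C@H]1C[C@@]23CN(C)[C@H]4[C@H](C(=O)C(C)C)C[C@]2(CO)[C@H]4CCC2=C3[C@H]1CC2 | target

Total step count: 19. Longest linear sequence: 17 (steps 1, 2, 4, 5, 7–19).

Steps most likely to fail

Step 15. Loss of HCl back to dienes may outrun N-alkylation, and the amine may close at the other end of the allyl system (C3). The fallback sets out from 27 and comes back at 29, and replaces cation capture by a halonium-induced aminocyclisation under non-acidic, kinetic conditions. N-Iodosuccinimide in MeCN at −20 °C should activate the more accessible C11=C12 bond. The amine should then open the iodonium ion in anti fashion at the allylic tertiary C12 to give the 11-iodo cage amine F1. Tributyltin hydride/AIBN in toluene then removes the iodine and gives 29.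

Step 10. Closure of the seven-membered ring at a hindered, enolisable enone may be slow, so that proton transfer to the ylide and oligomerisation take over. The fallback sets out from 16 and comes back at 19, and uses a carbonyl addition instead of an olefination. Finkelstein exchange (NaI, acetone) gives the primary iodide F2. SmI2 with catalytic NiI2 in THF should effect an intramolecular Barbier 1,2-addition to C12 and give the tetracyclic tertiary allylic alcohol F3. Acid-catalysed dehydration (PPTS, benzene, reflux) then gives 19.

Step 19. The Grignard reagent may attack or enolise the methyl ester, reduce the lactone by β-hydride transfer, or add twice. The fallback sets out from 33 and comes back at 34, and splits the acylation into two controlled events. The aluminium amide from MeNH(OMe)·HCl and Me3Al in CH2Cl2 should open only the strained lactone to the hydroxy Weinreb amide F4. Its chelated adduct with i-PrMgCl (THF, −20 °C) should then collapse to 34 only on work-up.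

Further compounds
F1 | step 15 | 11-iodo cage amine | COC(=O)C1(C(=O)OC)CC2=C3[C@H]1CC[C@]34[C@H](I)C[C@H]5[C@@H](N4C[Si](C)(C)C)[C@H]6C[C@@]25COC6=O
F2 | step 10 | primary iodide corresponding to 16 | COC(=O)C1(C(=O)OC)CC([C@]3(CO[Si](c4ccccc4)(c4ccccc4)C(C)(C)C)CC(C(=O)OC)=C[C@@H]3CCI)=C2C(=O)CC[C@H]21
F3 | step 10 | tetracyclic tertiary allylic alcohol (C12–OH, either epimer) | COC(=O)C1(C(=O)OC)CC2=C3[C@H]1CCC3(O)CC[C@H]4C=C(C(=O)OC)C[C@@]24CO[Si](c5ccccc5)(c5ccccc5)C(C)(C)C
F4 | step 19 | hydroxy Weinreb amide | COC(=O)[C@H]1C[C@@]23CN(C)[C@H]4[C@H](C(=O)N(C)OC)C[C@]2(CO)[C@H]4CCC2=C3[C@H]1CC2
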